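**Retrosynthetic overview**
- Numbering: half A has C1 (biaryl carbon), C2 (O), C4 and C5 (OMe), C7 (Me). The other half has C1' (biaryl carbon), C2' (Me), C3' (H), C4' (O), C4a', C5' (OMe), C6' (O), C8a'. Ring C is C1'-C4' plus C4a' and C8a'; ring D is its benzo partner.
- Feature used: the run C1'(aryl)-C2'(Me)-C3'(H)-C4'(O) of ring C matches the run C6-C5-C4-C3 of a 2-pyrone. The C5' methoxy group stands beside fusion carbon C4a', so ring D can enter as an aryne C4a'≡C8a' polarised by that methoxy group.
- Disconnections: (a) three O-benzyl groups; (b) C4'-C4a' and C1'-C8a' of ring C (pyrone plus aryne, then loss of CO2); (c) the pyrone into an aryl ethyl ketone (C6, C5, 5-Me), a one-carbon aminomethylene unit (C4) and benzyloxyketene (C3, C2); (d) the C1-acyl bond via the 1-bromonaphthalene.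
- (e) The oxygenated ring of naphthalene A comes from 3-methoxy-5-methylbenzyne and methyl acetoacetate (acyl-alkylation, then Claisen closure). The ring D aryne precursor comes from vanillin (benzylation, Baeyer-Villiger oxidation, ortho-silylation, triflation).
- Ring order: second ring of naphthalene A, then the pyrone ring, then ring C (which consumes the pyrone ring). Ring D and the first ring of A are bought.

Key step: step 17

Assumption: the target string fixes no configuration at the C1-C1' axis, so the racemic mixture of atropisomers is the goal.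
Abbreviation: naphthyl A = 2-(benzyloxy)-4,5-dimethoxy-7-methylnaphthalen-1-yl.

**Step 1**
Reactants: 1 3-methoxy-5-methylphenol
Product: 2 3-methoxy-5-methylphenyl isopropylcarbamate
Conditions: i-PrNCO, Et3N (cat.), CH2Cl2, rt
Reagents that add atoms: isopropyl isocyanate, CC(C)N=C=O
Why: Base-catalysed addition of the phenol O-H across the isocyanate (carbamoylation) installs a strong oxygen-based directing group in a form that can later be removed by a mild E1cB cleavage.

**Step 2**
Reactants: 2 3-methoxy-5-methylphenyl isopropylcarbamate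
Product: 6 3-methoxy-5-methyl-2-(trimethylsilyl)phenyl isopropylcarbamate, via N-TBS carbamate 3 (not isolated), via aryllithium 4 (not isolated), via N-TBS C-TMS carbamate 5 (not isolated)
Conditions: TBSOTf, TMEDA, Et2O, 0 °C to rt; n-BuLi, TMEDA, -78 °C; TMSCl, -78 °C to rt; aq NaHSO4
Reagents that add atoms: chlorotrimethylsilane, C[Si](C)(C)Cl (TBSOTf, CC(C)(C)[Si](C)(C)OS(=O)(=O)C(F)(F)F, leaves atoms only in 3 to 5)
Why: Directed ortho-metalation, in which transient N-silylation masks the acidic N-H, the carbamate and methoxy groups together steer n-BuLi to the C-H between them, TMSCl traps the aryllithium, and the acidic work-up hydrolyses only the labile N-Si bond.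

**Step 3**
Reactants: 6 3-methoxy-5-methyl-2-(trimethylsilyl)phenyl isopropylcarbamate
Product: 8 3-methoxy-5-methyl-2-(trimethylsilyl)phenyl trifluoromethanesulfonate, via silylphenol 7 (not isolated)
Conditions: DBU, Et2NH, MeCN, 40 °C; then PhNTf2, rt
Reagents that add atoms: N-phenylbis(trifluoromethanesulfonimide), O=S(=O)(N(c1ccccc1)S(=O)(=O)C(F)(F)F)C(F)(F)F
Why: E1cB cleavage of the secondary carbamate followed by O-triflation in one flask, in which diethylamine traps the expelled isocyanate as a urea, PhNTf2 sulfonylates the phenoxide, and the aryl C-Si bond is left alone.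

**Step 4**
Reactants: 8 3-methoxy-5-methyl-2-(trimethylsilyl)phenyl trifluoromethanesulfonate; 9 methyl acetoacetate
Product: 11 methyl 2-(2-acetyl-3-methoxy-5-methylphenyl)acetate, via aryne 10 (not isolated)
Conditions: CsF, MeCN, 80 °C
Reagents that add atoms: none
Why: Aryne acyl-alkylation (formal insertion of the aryne into the C2-C3 bond of the β-keto ester), in which the enolate carbon attacks the more electrophilic aryne carbon meta to the methoxy group, so that after acyl transfer the acetyl group sits ortho to OMe and the CH2CO2Me arm sits on the former triflate carbon.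

**Step 5**
Reactants: 11 methyl 2-(2-acetyl-3-methoxy-5-methylphenyl)acetate
Product: 12 8-methoxy-6-methylnaphthalene-1,3-diol
Conditions: KOt-Bu, THF, 0 °C to rt, argon; 1 M HCl
Reagents that add atoms: none
Why: Intramolecular Claisen (Dieckmann-type) condensation, in which the methyl ketone enolate attacks the ester in a 6-exo-trig closure and aromatisation to the naphthalenediolate makes the closure irreversible, with oxygen excluded because the diolate is easily oxidised.

**Step 6**
Reactants: 12 8-methoxy-6-methylnaphthalene-1,3-diol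
Product: 13 3-(benzyloxy)-8-methoxy-6-methylnaphthalen-1-ol
Conditions: BnBr (1.0 equiv), K2CO3, acetone, rt, argon
Reagents that add atoms: benzyl bromide, BrCc1ccccc1
Why: Williamson etherification under substrate control, since the C1 hydroxyl is hydrogen-bonded to and crowded by the peri methoxy group, so one equivalent of benzyl bromide should take the free C3 hydroxyl, and the aprotic medium favours O- over C-benzylation.

**Step 7**
Reactants: 13 3-(benzyloxy)-8-methoxy-6-methylnaphthalen-1-ol
Product: 14 3-(benzyloxy)-1,8-dimethoxy-6-methylnaphthalene (naphthyl A-H)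
Conditions: MeI, K2CO3, DMF, 40 °C
Reagents that add atoms: iodomethane, CI
Why: Williamson methylation of the remaining peri hydroxyl, for which a small electrophile in a dipolar aprotic solvent overcomes hydrogen bonding and crowding.

**Step 8**
Reactants: 14 3-(benzyloxy)-1,8-dimethoxy-6-methylnaphthalene
Product: 15 2-(benzyloxy)-1-bromo-4,5-dimethoxy-7-methylnaphthalene (naphthyl A-Br)
Conditions: NBS, MeCN, 0 °C, dark
Reagents that add atoms: N-bromosuccinimide, O=C1CCC(=O)N1Br
Why: Electrophilic aromatic bromination at C1, an α position para to the C4 methoxy and ortho to the C2 benzyloxy group in the more electron-rich ring, while polar dark conditions suppress radical attack at the methyl and benzylic CH2 groups.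

**Step 9**
Reactants: 15 2-(benzyloxy)-1-bromo-4,5-dimethoxy-7-methylnaphthalene; 16 N-methoxy-N-methylpropanamide
Product: 18 1-(naphthyl A)propan-1-one, via aryllithium 17 (not isolated)
Conditions: n-BuLi, THF, -78 °C; then 16, -78 to 0 °C; aq NH4Cl
Reagents that add atoms: none
Why: Bromine-lithium exchange at -78 °C outruns deprotonation of the benzyl ether, and the Weinreb ketone synthesis stops at the ketone, so the crowded bond at C1 (later the C1-C1' axis) is made by carbonyl addition rather than by cross-coupling.

**Step 10**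
Reactants: 18 1-(naphthyl A)propan-1-one
Product: 19 (E)-3-(dimethylamino)-2-methyl-1-(naphthyl A)prop-2-en-1-one
Conditions: t-BuOCH(NMe2)2, toluene, 110 °C
Reagents that add atoms: tert-butoxybis(dimethylamino)methane, CN(C)C(OC(C)(C)C)N(C)C
Why: Aminomethylenation of an enolisable ketone with an aminal ester, in which the released tert-butoxide deprotonates the only α-CH2, the enolate adds to the formamidinium ion, and loss of dimethylamine gives the more stable E vinylogous amide carrying the future C4 of the pyrone.

**Step 11**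
Reactants: 19 (E)-3-(dimethylamino)-2-methyl-1-(naphthyl A)prop-2-en-1-one; 20 (benzyloxy)acetyl chloride
Product: 23 3-(benzyloxy)-5-methyl-6-(naphthyl A)-2H-pyran-2-one, via benzyloxyketene 21 (not isolated), via aminodihydropyranone 22 (not isolated)
Conditions: 20 (slow addition), Et3N, toluene, 0 to 80 °C
Reagents that add atoms: none
Why: Formal (4+2) cycloaddition of a ketene (made by dehydrochlorination of the acid chloride) with the O=C-C=C unit of an α-aminomethylene ketone, followed by E1cB loss of dimethylamine, in which the α-methyl group blocks C-acylation, ring closure occurs far from the hindered aryl group, and the two stereocentres of 22 vanish on elimination.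

**Step 12**
Reactants: 24 vanillin
Product: 25 4-(benzyloxy)-3-methoxybenzaldehyde
Conditions: BnBr, K2CO3, DMF, rt
Reagents that add atoms: benzyl bromide, BrCc1ccccc1
Why: Williamson etherification of the only hydroxyl group, done before the oxidation so that the oxygen ortho to OMe (the future C6' oxygen) is the one that carries benzyl.

**Step 13**
Reactants: 25 4-(benzyloxy)-3-methoxybenzaldehyde
Product: 27 4-(benzyloxy)-3-methoxyphenol, via aryl formate 26 (not isolated)
Conditions: mCPBA, CH2Cl2, rt; then K2CO3 (cat.), MeOH, rt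
Reagents that add atoms: 3-chloroperbenzoic acid, O=C(OO)c1cccc(Cl)c1
Why: Baeyer-Villiger oxidation of an electron-rich benzaldehyde (the peracid form of the Dakin reaction), in which the 3,4-dialkoxyaryl group migrates in preference to hydride and mild methanolysis frees the phenol from its formate.

**Step 14**
Reactants: 27 4-(benzyloxy)-3-methoxyphenol
Product: 28 4-(benzyloxy)-3-methoxyphenyl isopropylcarbamate
Conditions: i-PrNCO, Et3N (cat.), CH2Cl2, rt
Reagents that add atoms: isopropyl isocyanate, CC(C)N=C=O
Why: The same base-catalysed carbamoylation as in step 1, chemoselective because the phenol is the only nucleophile present.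

**Step 15**
Reactants: 28 4-(benzyloxy)-3-methoxyphenyl isopropylcarbamate
Product: 32 4-(benzyloxy)-3-methoxy-2-(trimethylsilyl)phenyl isopropylcarbamate, via N-TBS carbamate 29 (not isolated), via aryllithium 30 (not isolated), via N-TBS C-TMS carbamate 31 (not isolated)
Conditions: TBSOTf, TMEDA, Et2O, 0 °C to rt; n-BuLi, TMEDA, -78 °C; TMSCl, -78 °C to rt; aq NaHSO4
Reagents that add atoms: chlorotrimethylsilane, C[Si](C)(C)Cl (TBSOTf, CC(C)(C)[Si](C)(C)OS(=O)(=O)C(F)(F)F, leaves atoms only in 29 to 31)
Why: Directed ortho-metalation as in step 2, since the C2-H flanked by the carbamate and the C3 methoxy group is by far the most kinetically acidic site, so n-BuLi/TMEDA at -78 °C should remove it faster than the C6-H or the benzylic CH2, and TMSCl fills the carbon that becomes C4a'.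

**Step 16**
Reactants: 32 4-(benzyloxy)-3-methoxy-2-(trimethylsilyl)phenyl isopropylcarbamate
Product: 34 4-(benzyloxy)-3-methoxy-2-(trimethylsilyl)phenyl trifluoromethanesulfonate, via silylphenol 33 (not isolated)
Conditions: DBU, Et2NH, MeCN, 40 °C; then PhNTf2, rt
Reagents that add atoms: N-phenylbis(trifluoromethanesulfonimide), O=S(=O)(N(c1ccccc1)S(=O)(=O)C(F)(F)F)C(F)(F)F
Why: The same E1cB carbamate cleavage and in-flask O-triflation as in step 3, to which benzyl and methyl ethers and the aryl C-Si bond are inert.

**Step 17**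
Reactants: 23 3-(benzyloxy)-5-methyl-6-(naphthyl A)-2H-pyran-2-one; 34 4-(benzyloxy)-3-methoxy-2-(trimethylsilyl)phenyl trifluoromethanesulfonate
Product: 37 4,6-bis(benzyloxy)-5-methoxy-2-methyl-1-(naphthyl A)naphthalene, via aryne 35 (not isolated), via bridged lactone 36 (not isolated)
Conditions: CsF, MeCN/toluene 1:1, 60 °C, slow addition of 34 (excess)
Reagents that add atoms: none
Why: Fluoride attacks silicon of 34 and triflate departs to give aryne 35, whose strained in-plane π bond adds suprafacially across C3 and C6 of pyrone 23 in a concerted but asynchronous (4+2) cycloaddition to bridged lactone 36, which expels CO2 by retro-(4+2) reaction at the reaction temperature and leaves ring C aromatic. The closest known reaction type is the Diels-Alder/decarboxylation sequence of 2-pyrones with arynes from o-silylaryl triflates, which gives naphthalenes directly. Ring C is closed by intermolecular (4+2) annulation, with C4'-C4a' and C1'-C8a' formed in the same event, four ring atoms coming from the pyrone and two from the aryne. The two bridgehead stereocentres of 36 disappear with CO2 and the hindered C1-C1' axis arises without control, so 37 is racemic, as the target string allows. Regioselectivity is the one selectivity needed: the C5' methoxy group (reinforced inductively by the neighbouring benzyloxy group) distorts 35 so that the carbon meta to it, the future C8a', is the more linear and electrophilic one, the 3-benzyloxy donor places the larger HOMO coefficient of the diene on C6 as in a 1-alkoxydiene, and the bulky naphthyl A prefers the aryne end remote from OMe, so electronic and steric bias both pair C6 with C8a' and C3 with C4a'. Slow addition of 34 keeps the aryne concentration low so that the slow attack at the shielded C6 can compete with aryne self-consumption, and any minor regioisomer should be separable at this fully protected stage.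

**Step 18**
Reactants: 37 4,6-bis(benzyloxy)-5-methoxy-2-methyl-1-(naphthyl A)naphthalene
Product: 38 4,5,5'-trimethoxy-2',7-dimethyl-[1,1'-binaphthalene]-2,4',6'-triol (CNP0288130.0, racemic)
Conditions: H2 (1 atm), 10% Pd/C, EtOAc/MeOH, rt
Reagents that add atoms: none
Why: Catalytic hydrogenolysis cleaves the three O-benzyl bonds while the methyl ethers and naphthalene rings are inert at one atmosphere and room temperature, and no stereocentre is involved.

**Compound list**
1 | 3-methoxy-5-methylphenol | COc1cc(C)cc(O)c1 | starting material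
2 | 3-methoxy-5-methylphenyl isopropylcarbamate | COc1cc(C)cc(OC(=O)NC(C)C)c1 | intermediate
3 | 3-methoxy-5-methylphenyl N-(tert-butyldimethylsilyl)-N-isopropylcarbamate | COc1cc(C)cc(OC(=O)N(C(C)C)[Si](C)(C)C(C)(C)C)c1 | intermediate
4 | 2-lithio derivative of 3 | [Li]c1c(OC)cc(C)cc1OC(=O)N(C(C)C)[Si](C)(C)C(C)(C)C | intermediate
5 | 3-methoxy-5-methyl-2-(trimethylsilyl)phenyl N-(tert-butyldimethylsilyl)-N-isopropylcarbamate | COc1cc(C)cc(OC(=O)N(C(C)C)[Si](C)(C)C(C)(C)C)c1[Si](C)(C)C | intermediate
6 | 3-methoxy-5-methyl-2-(trimethylsilyl)phenyl isopropylcarbamate | COc1cc(C)cc(OC(=O)NC(C)C)c1[Si](C)(C)C | intermediate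
7 | 3-methoxy-5-methyl-2-(trimethylsilyl)phenol | COc1cc(C)cc(O)c1[Si](C)(C)C | intermediate
8 | 3-methoxy-5-methyl-2-(trimethylsilyl)phenyl trifluoromethanesulfonate | COc1cc(C)cc(OS(=O)(=O)C(F)(F)F)c1[Si](C)(C)C | intermediate
9 | methyl acetoacetate | COC(=O)CC(C)=O | starting material
10 | 3-methoxy-5-methylbenzyne | COC1=CC(C)=CC#C1 | intermediate
11 | methyl 2-(2-acetyl-3-methoxy-5-methylphenyl)acetate | COC(=O)Cc1cc(C)cc(OC)c1C(C)=O | intermediate
12 | 8-methoxy-6-methylnaphthalene-1,3-diol | COc1cc(C)cc2cc(O)cc(O)c12 | intermediate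
13 | 3-(benzyloxy)-8-methoxy-6-methylnaphthalen-1-ol | COc1cc(C)cc2cc(OCc3ccccc3)cc(O)c12 | intermediate
14 | 3-(benzyloxy)-1,8-dimethoxy-6-methylnaphthalene | COc1cc(C)cc2cc(OCc3ccccc3)cc(OC)c12 | intermediate
15 | 2-(benzyloxy)-1-bromo-4,5-dimethoxy-7-methylnaphthalene | COc1cc(C)cc2c(Br)c(OCc3ccccc3)cc(OC)c12 | intermediate
16 | N-methoxy-N-methylpropanamide | CCC(=O)N(C)OC | starting material
17 | [2-(benzyloxy)-4,5-dimethoxy-7-methylnaphthalen-1-yl]lithium | [Li]c1c(OCc2ccccc2)cc(OC)c2c(OC)cc(C)cc12 | intermediate
18 | 1-[2-(benzyloxy)-4,5-dimethoxy-7-methylnaphthalen-1-yl]propan-1-one | CCC(=O)c1c(OCc2ccccc2)cc(OC)c2c(OC)cc(C)cc12 | intermediate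
19 | (E)-1-[2-(benzyloxy)-4,5-dimethoxy-7-methylnaphthalen-1-yl]-3-(dimethylamino)-2-methylprop-2-en-1-one | CN(C)/C=C(\C)C(=O)c1c(OCc2ccccc2)cc(OC)c2c(OC)cc(C)cc12 | intermediate
20 | (benzyloxy)acetyl chloride | O=C(Cl)COCc1ccccc1 | starting material
21 | (benzyloxy)ketene | O=C=COCc1ccccc1 | intermediate
22 | 3-(benzyloxy)-4-(dimethylamino)-5-methyl-6-(naphthyl A)-3,4-dihydro-2H-pyran-2-one (mixture of diastereomers, racemic) | CN(C)C1C(C)=C(c2c(OCc3ccccc3)cc(OC)c3c(OC)cc(C)cc23)OC(=O)C1OCc1ccccc1 | intermediate
23 | 3-(benzyloxy)-5-methyl-6-(naphthyl A)-2H-pyran-2-one | O=c1oc(-c2c(OCc3ccccc3)cc(OC)c3c(OC)cc(C)cc23)c(C)cc1OCc1ccccc1 | intermediate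
24 | vanillin | COc1cc(C=O)ccc1O | starting material
25 | 4-(benzyloxy)-3-methoxybenzaldehyde | COc1cc(C=O)ccc1OCc1ccccc1 | intermediate
26 | 4-(benzyloxy)-3-methoxyphenyl formate | COc1cc(OC=O)ccc1OCc1ccccc1 | intermediate
27 | 4-(benzyloxy)-3-methoxyphenol | COc1cc(O)ccc1OCc1ccccc1 | intermediate
28 | 4-(benzyloxy)-3-methoxyphenyl isopropylcarbamate | COc1cc(OC(=O)NC(C)C)ccc1OCc1ccccc1 | intermediate
29 | 4-(benzyloxy)-3-methoxyphenyl N-(tert-butyldimethylsilyl)-N-isopropylcarbamate | COc1cc(OC(=O)N(C(C)C)[Si](C)(C)C(C)(C)C)ccc1OCc1ccccc1 | intermediate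
30 | 2-lithio derivative of 29 | [Li]c1c(OC)c(OCc2ccccc2)ccc1OC(=O)N(C(C)C)[Si](C)(C)C(C)(C)C | intermediate
31 | 4-(benzyloxy)-3-methoxy-2-(trimethylsilyl)phenyl N-(tert-butyldimethylsilyl)-N-isopropylcarbamate | COc1c(OCc2ccccc2)ccc(OC(=O)N(C(C)C)[Si](C)(C)C(C)(C)C)c1[Si](C)(C)C | intermediate
32 | 4-(benzyloxy)-3-methoxy-2-(trimethylsilyl)phenyl isopropylcarbamate | COc1c(OCc2ccccc2)ccc(OC(=O)NC(C)C)c1[Si](C)(C)C | intermediate
33 | 4-(benzyloxy)-3-methoxy-2-(trimethylsilyl)phenol | COc1c(OCc2ccccc2)ccc(O)c1[Si](C)(C)C | intermediate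
34 | 4-(benzyloxy)-3-methoxy-2-(trimethylsilyl)phenyl trifluoromethanesulfonate | COc1c(OCc2ccccc2)ccc(OS(=O)(=O)C(F)(F)F)c1[Si](C)(C)C | intermediate
35 | 4-(benzyloxy)-3-methoxybenzyne | COC1=C(OCc2ccccc2)C=CC#C1 | intermediate
36 | bridged lactone: 4',6'-bis(benzyloxy)-5'-methoxy-2'-methyl-1'-(naphthyl A)-1',4'-dihydronaphthalene with an O-C(=O) bridge from C1' (O end) to C4' (C=O end), racemic | O=C1OC2(c3c(OCc4ccccc4)cc(OC)c4c(OC)cc(C)cc34)C(C)=CC1(OCc1ccccc1)c1c(OC)c(OCc3ccccc3)ccc12 | intermediate
37 | 4,6-bis(benzyloxy)-5-methoxy-2-methyl-1-(naphthyl A)naphthalene (racemic axis) | COc1c(OCc2ccccc2)ccc2c(-c3c(OCc4ccccc4)cc(OC)c4c(OC)cc(C)cc34)c(C)cc(OCc3ccccc3)c12 | intermediate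
38 | 4,5,5'-trimethoxy-2',7-dimethyl-[1,1'-binaphthalene]-2,4',6'-triol (CNP0288130.0) | COc1cc(C)cc2c(-c3c(C)cc(O)c4c(OC)c(O)ccc34)c(O)cc(OC)c12 | target

**Step count**
Total step count: 18.
Longest linear sequence: 13 steps (steps 1 to 11, then 17 and 18).

**Steps most likely to fail**

1. **Step 17.** Both faces of C6 are shielded by the perpendicular naphthyl A. Cycloaddition may therefore be slower than self-consumption of the aryne, and regiocontrol across the aryne may erode.
   - Fallback: the diene class is changed to a furan, a much more reactive partner for arynes, and the C4' oxygen is then supplied by the furan oxygen. The fallback sets out from ketone 18 and triflate 34 and comes back to the route at target 38.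
   - The lithium enolate of 18 (LDA, THF, -78 °C) is allylated with allyl bromide to racemic 2-methyl-1-(naphthyl A)pent-4-en-1-one F1.
   - Lemieux-Johnson cleavage (OsO4 cat., NaIO4, 2,6-lutidine, dioxane/water) gives 3-methyl-4-(naphthyl A)-4-oxobutanal F2.
   - Paal-Knorr cyclodehydration (TsOH cat., toluene, reflux) gives 3-methyl-2-(naphthyl A)furan F3.
   - Aryne 35, released from 34 with CsF in MeCN, adds across furan C2 and C5, with the bulky C2 end going to the aryne carbon remote from OMe. This gives racemic 6-(benzyloxy)-5-methoxy-2-methyl-1-(naphthyl A)-1,4-epoxy-1,4-dihydronaphthalene F4.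
   - Catalytic TsOH in CH2Cl2 ionises the tertiary, doubly benzylic C1'-O bond, and loss of the C4' proton gives 7-(benzyloxy)-8-methoxy-3-methyl-4-(naphthyl A)naphthalen-1-ol F5.
   - Hydrogenolysis of the two benzyl ethers of F5 over Pd/C gives 38.

2. **Step 11.** Dimerisation of the ketene, or its consumption by the liberated amine, may outrun the cycloaddition, and the elimination of dimethylamine may stay incomplete.
   - Fallback: the pyrone is assembled from an alkyne instead of a ketone. The fallback sets out from bromide 15 and comes back to the route at pyrone 23.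
   - Stille coupling of 15 with tributyl(prop-1-yn-1-yl)stannane (Pd(PPh3)4, toluene, 110 °C) gives 2-(benzyloxy)-4,5-dimethoxy-7-methyl-1-(prop-1-yn-1-yl)naphthalene F6.
   - Oxidative annulation of F6 with 2-(benzyloxy)acrylic acid ([Cp*RhCl2]2 cat., Ag2CO3, DMF, 120 °C) proceeds by vinylic C-H activation, alkyne insertion and C-O bond formation. The aryl group should end up next to the ring oxygen and the methyl group at C5, as is usual for aryl alkyl alkynes, which gives 23.

3. **Step 6.** Site selectivity between the two hydroxyl groups may be lost, C-benzylation of the resorcinol-like ring may compete, and the diol may oxidise in air under base.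
   - Fallback: a silyl relay replaces direct benzylation. The fallback sets out from diol 12 and comes back to the route at compound 14.
   - The bulky TIPSCl (imidazole, DMF, 0 °C) can reach only the unhindered oxygen and cannot C-alkylate, giving 8-methoxy-6-methyl-3-[(triisopropylsilyl)oxy]naphthalen-1-ol F7.
   - Methylation (MeI, K2CO3, DMF) gives [(4,5-dimethoxy-7-methylnaphthalen-2-yl)oxy]triisopropylsilane F8.
   - TBAF in THF gives 4,5-dimethoxy-7-methylnaphthalen-2-ol F9.
   - Benzylation of F9 (BnBr, K2CO3, DMF) gives 14.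

**Further compounds**
F1 | step 17 | 2-methyl-1-(naphthyl A)pent-4-en-1-one (racemic) | C=CCC(C)C(=O)c1c(OCc2ccccc2)cc(OC)c2c(OC)cc(C)cc12
F2 | step 17 | 3-methyl-4-(naphthyl A)-4-oxobutanal (racemic) | O=CCC(C)C(=O)c1c(OCc2ccccc2)cc(OC)c2c(OC)cc(C)cc12
F3 | step 17 | 3-methyl-2-(naphthyl A)furan | Cc1ccoc1-c1c(OCc2ccccc2)cc(OC)c2c(OC)cc(C)cc12
F4 | step 17 | 6-(benzyloxy)-5-methoxy-2-methyl-1-(naphthyl A)-1,4-epoxy-1,4-dihydronaphthalene (racemic) | COc1c(OCc2ccccc2)ccc2c1C1C=C(C)C2(c2c(OCc3ccccc3)cc(OC)c3c(OC)cc(C)cc23)O1
F5 | step 17 | 7-(benzyloxy)-8-methoxy-3-methyl-4-(naphthyl A)naphthalen-1-ol | COc1c(OCc2ccccc2)ccc2c(-c3c(OCc4ccccc4)cc(OC)c4c(OC)cc(C)cc34)c(C)cc(O)c12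
F6 | step 11 | 2-(benzyloxy)-4,5-dimethoxy-7-methyl-1-(prop-1-yn-1-yl)naphthalene | CC#Cc1c(OCc2ccccc2)cc(OC)c2c(OC)cc(C)cc12
F7 | step 6 | 8-methoxy-6-methyl-3-[(triisopropylsilyl)oxy]naphthalen-1-ol | COc1cc(C)cc2cc(O[Si](C(C)C)(C(C)C)C(C)C)cc(O)c12
F8 | step 6 | [(4,5-dimethoxy-7-methylnaphthalen-2-yl)oxy]triisopropylsilane | COc1cc(C)cc2cc(O[Si](C(C)C)(C(C)C)C(C)C)cc(OC)c12
F9 | step 6 | 4,5-dimethoxy-7-methylnaphthalen-2-ol | COc1cc(C)cc2cc(O)cc(OC)c12
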